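**Plan**

1. Retrosynthesis (tetrahydropyran numbered O1, C2 = CH bearing the quaternary carbinol carbon, C3 = CH–OAng, C4, C5 = α-carbon of the γ-lactone, C6 = OCH2): cut the acetyl C=O (alkyne hydration), then the C=C of the nine-membered lactone (intramolecular Horner–Wadsworth–Emmons) and its tertiary ester C–O, then the angelate and the γ-lactone C–O, and last, in one operation, O1–C2 and C4–C5.
2. Enabling feature: O1–C6–C5–C(=O) is a 3-hydroxypropanoate, nucleophilic at C5 (enolate) and O1 (alkoxide), and C2 and C4 flank the oxygenated C3. Tying the C3 oxygen and C4 into a butenolide makes C4 a Michael acceptor; an epoxide across C2 and the carbinol carbon makes C2 an electrophile that already carries the tertiary oxygen. The two extra butenolide carbons become the lactone CH–O carbon and the ring-alkene CH.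
3. Forward order: enynol 1 → epoxy aldehyde 5 → butenolide 10; the dianion of 11 is joined to 10 and the tetrahydropyran closes (step 7); hydroxylation, lactol, methylenation with relactonisation give the γ-lactone; angelate; phosphonate; alkene cleavage; the nine-membered lactone closes; alkyne hydration gives the acetyl group.
4. Stereochemistry: tartrate-controlled epoxidation fixes the epoxide (C2 by inversion, carbinol carbon by retention); Felkin–Anh addition then Mitsunobu inversion fixes C3; the butenolide relays C3 to C4 (anti addition) and to the lactone CH–O carbon (anti hydroxylation); C5 settles by equilibration to the cis-fused lactone; the ring alkene is Z by ring size.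
5. Compounds 1, 6, 8, 11, 21 and 24 are commercial.

Key step: step 7

Remark: pyran C5, formed in step 7, is epimerisable; 13 to 19 are drawn as the epimer that leads to the target, and step 10 is where this centre is settled.

**Route**

Step 1
Reactants: 1 (Z)-3-methylpent-2-en-4-yn-1-ol
Product: 3 (Z)-3-methyl-5-(trimethylsilyl)pent-2-en-4-yn-1-ol, via bis-silyl ether 2 (not isolated)
Conditions: EtMgBr (2.2 equiv), THF, 0 → 40 °C; Me3SiCl (2.3 equiv), 0 → 23 °C; then 1 M H2SO4, 23 °C
Reagents that add atoms: chlorotrimethylsilane C[Si](C)(C)Cl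
Why: Double deprotonation, bis-silylation and selective acid hydrolysis of the O–Si bond (alkyne C-silylation) cap the acidic alkyne C–H, which would interfere with the metathesis catalyst of step 6 and the enolates of steps 7 and 8; no stereocentre is formed and the Z-alkene is untouched.

Step 2
Reactants: 3 (Z)-3-methyl-5-(trimethylsilyl)pent-2-en-4-yn-1-ol
Product: 4 [(2R,3S)-3-methyl-3-[(trimethylsilyl)ethynyl]oxiran-2-yl]methanol
Conditions: Ti(OiPr)4 (0.1 equiv), D-(−)-diethyl tartrate (0.12 equiv), t-BuOOH (2 equiv), 4 Å molecular sieves, CH2Cl2, −20 °C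
Reagents that add atoms: tert-butyl hydroperoxide CC(C)(C)OO
Why: Sharpless asymmetric epoxidation of the primary allylic alcohol, in which the D-tartrate ligand directs oxygen to the face that gives the 2R,3S epoxide and the Z geometry places the alkynyl group cis to the hydroxymethyl group.

Step 3
Reactants: 4 [(2R,3S)-3-methyl-3-[(trimethylsilyl)ethynyl]oxiran-2-yl]methanol
Product: 5 (2S,3S)-3-methyl-3-[(trimethylsilyl)ethynyl]oxirane-2-carbaldehyde
Conditions: TEMPO (0.1 equiv), PhI(OAc)2 (1.1 equiv), CH2Cl2, 23 °C
Reagents that add atoms: none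
Why: Nitroxyl-catalysed oxidation of the primary alcohol under neutral conditions should stop at the aldehyde and leave the epoxide and the α-stereocentre untouched (the descriptor changes only through the priority rules).

Step 4
Reactants: 5 (2S,3S)-3-methyl-3-[(trimethylsilyl)ethynyl]oxirane-2-carbaldehyde; 6 vinylmagnesium bromide
Product: 7 (1R)-1-[(2R,3S)-3-methyl-3-[(trimethylsilyl)ethynyl]oxiran-2-yl]prop-2-en-1-ol
Conditions: 6 (1.2 equiv), THF, −78 °C; then H2O
Reagents that add atoms: none
Why: Grignard addition to the α,β-epoxy aldehyde under Felkin–Anh control (attack anti to the oxirane C–O bond) should give mainly the erythro carbinol, whose configuration is inverted in step 5.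

Step 5
Reactants: 7 (1R)-1-[(2R,3S)-3-methyl-3-[(trimethylsilyl)ethynyl]oxiran-2-yl]prop-2-en-1-ol; 8 acrylic acid
Product: 9 (1S)-1-[(2R,3S)-3-methyl-3-[(trimethylsilyl)ethynyl]oxiran-2-yl]prop-2-en-1-yl prop-2-enoate
Conditions: 8 (1.5 equiv), PPh3 (1.5 equiv), diisopropyl azodicarboxylate (1.5 equiv), THF, 0 → 23 °C
Reagents that add atoms: none
Why: Mitsunobu esterification displaces the activated carbinol oxygen by acrylate with SN2 inversion, turning the erythro alcohol into the threo acrylate that carries the configuration required at pyran C3.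

Step 6
Reactants: 9 (1S)-1-[(2R,3S)-3-methyl-3-[(trimethylsilyl)ethynyl]oxiran-2-yl]prop-2-en-1-yl prop-2-enoate
Product: 10 (5S)-5-[(2R,3S)-3-methyl-3-[(trimethylsilyl)ethynyl]oxiran-2-yl]furan-2(5H)-one
Conditions: second-generation Grubbs catalyst RuCl2(=CHPh)(H2IMes)(PCy3) (0.05 equiv), CH2Cl2 (0.01 M), 40 °C
Reagents that add atoms: none
Why: Ring-closing metathesis of the acrylate with the vinyl group gives the butenolide with loss of ethene, while the silyl-capped alkyne and the epoxide are spectators and no stereocentre is touched.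

Step 7
Reactants: 10 (5S)-5-[(2R,3S)-3-methyl-3-[(trimethylsilyl)ethynyl]oxiran-2-yl]furan-2(5H)-one; 11 tert-butyl 3-hydroxypropanoate
Product: 14 tert-butyl (3aR,4S,7S,7aS)-7-[(2S)-2-hydroxy-4-(trimethylsilyl)but-3-yn-2-yl]-2-oxohexahydro-4H-furo[2,3-c]pyran-4-carboxylate, via dilithium dianion 12 (not isolated), via Michael adduct 13 (not isolated)
Conditions: 11 (1.3 equiv), LiN(i-Pr)2 (2.6 equiv), THF, −78 → −30 °C; 10, THF–DMPU, −78 °C; t-BuOH (1.3 equiv), −78 → 23 °C; then AcOH
Reagents that add atoms: none
Why: The dilithium β-oxido enolate 12 adds through carbon to the β-carbon of butenolide 10 (the future pyran C4; conjugate addition of an ester enolate to a 5-substituted furan-2(5H)-one is the closest known reaction type), and once tert-butanol has protonated the lactone enolate of 13 the pendant lithium alkoxide opens the adjacent epoxide at the future C2 (intramolecular alkoxide opening of an epoxide), so that C4–C5 and O1–C2 form in one flask. The only ring closed is the tetrahydropyran, by 6-exo-tet attack on the secondary epoxide carbon, whereas the C–C bond joins the two fragments. C4 is set by addition anti to the oxiranyl group on the butenolide γ-carbon, C2 by inversion at the epoxide carbon, and the tertiary carbinol carbon keeps the epoxide configuration, while C5 is epimerisable and is settled in step 10. The step needs carbon before oxygen attack and 1,4- before 1,2-addition (ester enolate at −78 °C with DMPU), conjugate addition before γ-deprotonation of the butenolide (low temperature, no free amide base left), and attack at C2 instead of the quaternary carbon (6-exo against 7-endo, basic medium).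

Step 8
Reactants: 14 tert-butyl (3aR,4S,7S,7aS)-7-[(2S)-2-hydroxy-4-(trimethylsilyl)but-3-yn-2-yl]-2-oxohexahydro-4H-furo[2,3-c]pyran-4-carboxylate
Product: 16 tert-butyl (3S,3aS,4S,7S,7aS)-3-hydroxy-7-[(2S)-2-hydroxy-4-(trimethylsilyl)but-3-yn-2-yl]-2-oxohexahydro-4H-furo[2,3-c]pyran-4-carboxylate, via dipotassium enolate 15 (not isolated)
Conditions: KN(SiMe3)2 (2.3 equiv), THF, −78 °C; 2-(phenylsulfonyl)-3-phenyloxaziridine (1.4 equiv), −78 °C; then AcOH
Reagents that add atoms: 2-(phenylsulfonyl)-3-phenyloxaziridine O=S(=O)(c1ccccc1)N1OC1c1ccccc1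
Why: Kinetic enolisation occurs at the lactone CH2 (more acidic and less hindered than the tertiary ester α-CH), and electrophilic hydroxylation of the enolate by the N-sulfonyloxaziridine should take place anti to the adjacent pyran C4 substituent, which sets the new carbinol centre trans to it.

Step 9
Reactants: 16 tert-butyl (3S,3aS,4S,7S,7aS)-3-hydroxy-7-[(2S)-2-hydroxy-4-(trimethylsilyl)but-3-yn-2-yl]-2-oxohexahydro-4H-furo[2,3-c]pyran-4-carboxylate
Product: 17 lactol of 16 (2-hydroxy in place of 2-oxo; both anomers)
Conditions: i-Bu2AlH (3.5 equiv), CH2Cl2, −78 °C; then aqueous potassium sodium tartrate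
Reagents that add atoms: none
Why: Half-reduction of the γ-lactone to the lactol at low temperature, where the tert-butyl ester is too hindered to react and the two hydroxyl groups are only converted into aluminium alkoxides until work-up.

Step 10
Reactants: 17 lactol of 16
Product: 20 (1R,3aS,6S,7S,7aR)-1-ethenyl-7-hydroxy-6-[(2S)-2-hydroxybut-3-yn-2-yl]hexahydro-1H-furo[3,4-c]pyran-3-one, via methylenated hydroxy ester 18 (not isolated), via silylated lactone 19 (not isolated)
Conditions: Ph3PCH3Br (6 equiv), KOt-Bu (5.5 equiv), THF, 0 → 40 °C; MeOH, 23 °C; then 1 M HCl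
Reagents that add atoms: methyltriphenylphosphonium bromide C[P+](c1ccccc1)(c1ccccc1)c1ccccc1.[Br-]
Why: Wittig methylenation of the open hydroxy aldehyde form of the lactol frees the pyran C3 hydroxyl and an allylic alkoxide that closes the γ-lactone on the tert-butyl ester (5-exo-trig acyl substitution), the basic medium should equilibrate the epimerisable C5 to the cis-fused lactone expected to be the more stable ring fusion, and methanolic alkoxide then cleaves the alkynylsilane.

Step 11
Reactants: 20 (1R,3aS,6S,7S,7aR)-1-ethenyl-7-hydroxy-6-[(2S)-2-hydroxybut-3-yn-2-yl]hexahydro-1H-furo[3,4-c]pyran-3-one; 21 angelic acid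
Product: 23 (1R,3aS,6S,7S,7aS)-1-ethenyl-6-[(2S)-2-hydroxybut-3-yn-2-yl]-3-oxohexahydro-1H-furo[3,4-c]pyran-7-yl (2Z)-2-methylbut-2-enoate, via mixed anhydride 22 (not isolated)
Conditions: 21 (3 equiv), 2,4,6-trichlorobenzoyl chloride (3 equiv), Et3N (6 equiv), toluene, 23 °C; then 20, 80 °C
Reagents that add atoms: none
Why: Yamaguchi-type esterification through the mixed anhydride should acylate the secondary hydroxyl and leave the tertiary propargylic one, and the absence of a nucleophilic catalyst avoids Z to E isomerisation of the angelate.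

Step 12
Reactants: 23 angelate of 20; 24 2-(diethoxyphosphoryl)propanoic acid
Product: 25 2-(diethoxyphosphoryl)propanoate of the tertiary hydroxyl of 23
Conditions: 24 (3 equiv), N,N'-diisopropylcarbodiimide (3 equiv), 4-(dimethylamino)pyridine (0.2 equiv), CH2Cl2, 23 °C
Reagents that add atoms: none
Why: Steglich-type esterification in which carbodiimide activation of the phosphono acid (through the phosphonoketene) is strong enough to acylate the tertiary propargylic alcohol, whose slim alkynyl substituent keeps the hydroxyl accessible; the phosphonate α-carbon is a mixture that is erased in step 14.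

Step 13
Reactants: 25 phosphonate ester of 23
Product: 27 aldehyde (formyl in place of the ethenyl group of 25), via vicinal diol 26 (not isolated)
Conditions: OsO4 (0.02 equiv), NaIO4 (4 equiv), 2,6-lutidine (2 equiv), 1,4-dioxane–H2O (3:1), 23 °C
Reagents that add atoms: sodium periodate [Na+].[O-]I(=O)(=O)=O
Why: Lemieux–Johnson cleavage, in which OsO4 should dihydroxylate the monosubstituted alkene far faster than the trisubstituted conjugated angelate or the alkyne and periodate cleaves the diol to the aldehyde, with lutidine buffering to protect the adjacent stereocentre.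

Step 14
Reactants: 27 aldehyde
Product: 28 nine-membered (Z)-lactone (the target with ethynyl in place of acetyl)
Conditions: LiCl (10 equiv), DBU (3 equiv), MeCN (0.002 M), 0 → 23 °C
Reagents that add atoms: none
Why: Intramolecular Horner–Wadsworth–Emmons olefination under mild LiCl–amine conditions closes the nine-membered lactone because the aldehyde arm and the phosphonate arm are cis on the tetrahydropyran, and the ring should accommodate only the cis (Z) enoate.

Step 15
Reactants: 28 nine-membered (Z)-lactone with ethynyl group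
Product: 29 CNP0342803.2 (target)
Conditions: Ph3PAuCl (0.05 equiv), AgSbF6 (0.05 equiv), 1,4-dioxane–H2O (10:1), 23 °C
Reagents that add atoms: water O
Why: Gold-catalysed Markovnikov hydration of the terminal alkyne, assisted by the neighbouring ester carbonyl (5-exo-dig attack and hydrolysis of the dioxolenium ion), should convert the ethynyl group into the acetyl group without touching the quaternary stereocentre; keeping the ketone masked until now also prevents a five-ring olefination in step 14.

**Compound list**

1 | (Z)-3-methylpent-2-en-4-yn-1-ol | OC/C=C(C)\C#C | starting material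
2 | (Z)-trimethyl{[3-methyl-5-(trimethylsilyl)pent-2-en-4-yn-1-yl]oxy}silane | C[Si](C)(C)OC/C=C(C)\C#C[Si](C)(C)C | intermediate (not isolated)
3 | (Z)-3-methyl-5-(trimethylsilyl)pent-2-en-4-yn-1-ol | OC/C=C(C)\C#C[Si](C)(C)C | intermediate
4 | [(2R,3S)-3-methyl-3-[(trimethylsilyl)ethynyl]oxiran-2-yl]methanol | OC[C@H]1O[C@@]1(C)C#C[Si](C)(C)C | intermediate
5 | (2S,3S)-3-methyl-3-[(trimethylsilyl)ethynyl]oxirane-2-carbaldehyde | O=C[C@H]1O[C@@]1(C)C#C[Si](C)(C)C | intermediate
6 | vinylmagnesium bromide | C=C[Mg]Br | starting material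
7 | (1R)-1-[(2R,3S)-3-methyl-3-[(trimethylsilyl)ethynyl]oxiran-2-yl]prop-2-en-1-ol | C=C[C@@H](O)[C@H]1O[C@@]1(C)C#C[Si](C)(C)C | intermediate
8 | acrylic acid | C=CC(=O)O | starting material
9 | (1S)-1-[(2R,3S)-3-methyl-3-[(trimethylsilyl)ethynyl]oxiran-2-yl]prop-2-en-1-yl prop-2-enoate | C=C[C@H](OC(=O)C=C)[C@H]1O[C@@]1(C)C#C[Si](C)(C)C | intermediate
10 | (5S)-5-[(2R,3S)-3-methyl-3-[(trimethylsilyl)ethynyl]oxiran-2-yl]furan-2(5H)-one | O=C1C=C[C@H](O1)[C@H]2O[C@@]2(C)C#C[Si](C)(C)C | intermediate
11 | tert-butyl 3-hydroxypropanoate | OCCC(=O)OC(C)(C)C | starting material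
12 | dilithium dianion of 11 (chelated β-oxido ester enolate) | [Li]OC/C=C(\O[Li])OC(C)(C)C | intermediate (not isolated)
13 | dilithium salt of the Michael adduct (lactone enolate and primary alkoxide; epoxide intact) | [Li]OC1=C[C@H]([C@@H](CO[Li])C(=O)OC(C)(C)C)[C@H](O1)[C@H]2O[C@@]2(C)C#C[Si](C)(C)C | intermediate (not isolated)
14 | tert-butyl (3aR,4S,7S,7aS)-7-[(2S)-2-hydroxy-4-(trimethylsilyl)but-3-yn-2-yl]-2-oxohexahydro-4H-furo[2,3-c]pyran-4-carboxylate | O=C1C[C@H]2[C@H](O1)[C@H](OC[C@H]2C(=O)OC(C)(C)C)[C@@](C)(O)C#C[Si](C)(C)C | intermediate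
15 | dipotassium alkoxide–enolate of 14 | [K]OC1=C[C@H]2[C@H](O1)[C@H](OC[C@H]2C(=O)OC(C)(C)C)[C@@](C)(O[K])C#C[Si](C)(C)C | intermediate (not isolated)
16 | tert-butyl (3S,3aS,4S,7S,7aS)-3-hydroxy-7-[(2S)-2-hydroxy-4-(trimethylsilyl)but-3-yn-2-yl]-2-oxohexahydro-4H-furo[2,3-c]pyran-4-carboxylate | O=C1[C@@H](O)[C@H]2[C@H](O1)[C@H](OC[C@H]2C(=O)OC(C)(C)C)[C@@](C)(O)C#C[Si](C)(C)C | intermediate
17 | lactol of 16: tert-butyl (3S,3aS,4S,7S,7aS)-2,3-dihydroxy-7-[(2S)-2-hydroxy-4-(trimethylsilyl)but-3-yn-2-yl]hexahydro-4H-furo[2,3-c]pyran-4-carboxylate (both anomers) | OC1[C@@H](O)[C@H]2[C@H](O1)[C@H](OC[C@H]2C(=O)OC(C)(C)C)[C@@](C)(O)C#C[Si](C)(C)C | intermediate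
18 | tert-butyl (3S,4S,5S,6S)-5-hydroxy-4-[(1R)-1-hydroxyprop-2-en-1-yl]-6-[(2S)-2-hydroxy-4-(trimethylsilyl)but-3-yn-2-yl]oxane-3-carboxylate (present as potassium alkoxide) | C=C[C@@H](O)[C@H]1[C@H](O)[C@H](OC[C@H]1C(=O)OC(C)(C)C)[C@@](C)(O)C#C[Si](C)(C)C | intermediate (not isolated)
19 | (1R,3aS,6S,7S,7aR)-1-ethenyl-7-hydroxy-6-[(2S)-2-hydroxy-4-(trimethylsilyl)but-3-yn-2-yl]hexahydro-1H-furo[3,4-c]pyran-3-one | O[C@H]1[C@@H]2[C@@H](C=C)OC(=O)[C@@H]2CO[C@@H]1[C@@](C)(O)C#C[Si](C)(C)C | intermediate (not isolated)
20 | (1R,3aS,6S,7S,7aR)-1-ethenyl-7-hydroxy-6-[(2S)-2-hydroxybut-3-yn-2-yl]hexahydro-1H-furo[3,4-c]pyran-3-one | O[C@H]1[C@@H]2[C@@H](C=C)OC(=O)[C@@H]2CO[C@@H]1[C@@](C)(O)C#C | intermediate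
21 | angelic acid, (2Z)-2-methylbut-2-enoic acid | C/C=C(/C)C(=O)O | starting material
22 | angelic 2,4,6-trichlorobenzoic anhydride | C/C=C(/C)C(=O)OC(=O)c1c(Cl)cc(Cl)cc1Cl | intermediate (not isolated)
23 | (1R,3aS,6S,7S,7aS)-1-ethenyl-6-[(2S)-2-hydroxybut-3-yn-2-yl]-3-oxohexahydro-1H-furo[3,4-c]pyran-7-yl (2Z)-2-methylbut-2-enoate | C/C=C(/C)C(=O)O[C@H]1[C@@H]2[C@@H](C=C)OC(=O)[C@@H]2CO[C@@H]1[C@@](C)(O)C#C | intermediate
24 | 2-(diethoxyphosphoryl)propanoic acid | CCOP(=O)(OCC)C(C)C(=O)O | starting material
25 | 2-(diethoxyphosphoryl)propanoate of the tertiary hydroxyl of 23 (phosphonate α-carbon as a mixture) | C/C=C(/C)C(=O)O[C@H]1[C@@H]2[C@@H](C=C)OC(=O)[C@@H]2CO[C@@H]1[C@@](C)(OC(=O)C(C)P(=O)(OCC)OCC)C#C | intermediate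
26 | vicinal diol from 25 (1,2-dihydroxyethyl in place of ethenyl) | C/C=C(/C)C(=O)O[C@H]1[C@@H]2[C@@H](C(O)CO)OC(=O)[C@@H]2CO[C@@H]1[C@@](C)(OC(=O)C(C)P(=O)(OCC)OCC)C#C | intermediate (not isolated)
27 | aldehyde (formyl in place of the ethenyl group of 25) | C/C=C(/C)C(=O)O[C@H]1[C@@H]2[C@@H](C=O)OC(=O)[C@@H]2CO[C@@H]1[C@@](C)(OC(=O)C(C)P(=O)(OCC)OCC)C#C | intermediate
28 | nine-membered (Z)-lactone, the target with ethynyl in place of acetyl | C/C=C(/C)C(=O)O[C@H]1[C@@H]2[C@H]3/C=C(/C)C(=O)O[C@@](C)(C#C)[C@H]1OC[C@H]2C(=O)O3 | intermediate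
29 | CNP0342803.2 | C/C=C(/C)C(=O)O[C@H]1[C@@H]2[C@H]3/C=C(/C)C(=O)O[C@@](C)(C(C)=O)[C@H]1OC[C@H]2C(=O)O3 | target

**Totals and risks**

Total steps: 15. Longest linear sequence: 15 steps (1 → 29).

Steps most likely to fail:

1. Step 7. The basic dianion may take the γ-proton of the butenolide (with β-elimination of the epoxide) instead of adding. The lithium alkoxide may also open the epoxide too slowly, so that acyl transfer from the lactone to the alkoxide or decay of the lactone enolate intervenes. Fallback, setting out from 10 and 11 and returning at 14: 11 is converted with LiN(i-Pr)2 and Me3SiCl into the bis-silyl ketene acetal F1. F1 is added to 10 in a Mukaiyama–Michael reaction under fluoride catalysis (tetrabutylammonium difluorotriphenylsilicate), so that no strongly basic enolate is present, and mild acidic hydrolysis gives the neutral hydroxy epoxy lactone F2. A catalytic amount of KOt-Bu in THF then closes the tetrahydropyran by the same 6-exo epoxide opening to give 14.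

2. Step 14. Oligomerisation may compete with closure of the strained nine-membered ring, and the α-acyloxy aldehyde may epimerise under base. Fallback, setting out from 23 and returning at 28: acylation of the tertiary alcohol with 2-bromopropanoyl bromide and pyridine gives the α-bromo ester F3. Lemieux–Johnson cleavage as in step 13 gives the bromo aldehyde F4. SmI2 in THF then effects an intramolecular Reformatsky reaction, a closure with precedent for medium-ring lactones, to the β-hydroxy lactone F5. Mesylation and base-induced elimination (MsCl, Et3N, then DBU) give 28.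

3. Step 10. Equilibration of pyran C5 may be incomplete, so that trans-fused lactone is carried on, and excess ylide may intercept the ring-opened α-methylene lactone formed by β-elimination of the ring oxygen. Fallback, setting out from 17 and returning at 20: methylenation at 0 °C with immediate acetic acid quench gives the hydroxy ester 18 in isolated form. Acid-catalysed lactonisation (TsOH, toluene) gives 19 together with its trans-fused C5 epimer F6. The mixture is converted into the lactone enolate with LiN(SiMe3)2 and protonated kinetically from the convex face with 2,6-di-tert-butylphenol at −78 °C to give 19. Desilylation (K2CO3, MeOH, then dilute acid) gives 20.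

Further compounds
F1 | step 7 | {[1-(tert-butoxy)-3-[(trimethylsilyl)oxy]prop-1-en-1-yl]oxy}trimethylsilane | C[Si](C)(C)OCC=C(O[Si](C)(C)C)OC(C)(C)C
F2 | step 7 | neutral Michael adduct (protonated form of 13): γ-lactone bearing the CH(CH2OH)CO2tBu group trans to the intact epoxide arm | O=C1C[C@H]([C@@H](CO)C(=O)OC(C)(C)C)[C@H](O1)[C@H]2O[C@@]2(C)C#C[Si](C)(C)C
F3 | step 14 | 2-bromopropanoate of the tertiary hydroxyl of 23 | C/C=C(/C)C(=O)O[C@H]1[C@@H]2[C@@H](C=C)OC(=O)[C@@H]2CO[C@@H]1[C@@](C)(OC(=O)C(C)Br)C#C
F4 | step 14 | bromo aldehyde (formyl in place of the ethenyl group of F3) | C/C=C(/C)C(=O)O[C@H]1[C@@H]2[C@@H](C=O)OC(=O)[C@@H]2CO[C@@H]1[C@@](C)(OC(=O)C(C)Br)C#C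
F5 | step 14 | nine-membered β-hydroxy α-methyl lactone (hydrate of the ring alkene of 28; new centres as formed) | C/C=C(/C)C(=O)O[C@H]1[C@@H]2[C@H]3C(O)C(C)C(=O)O[C@@](C)(C#C)[C@H]1OC[C@H]2C(=O)O3
F6 | step 10 | trans-fused C5 epimer of 19 | O[C@H]1[C@@H]2[C@@H](C=C)OC(=O)[C@H]2CO[C@@H]1[C@@](C)(O)C#C[Si](C)(C)C
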